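(The readings stem from a simulated flask for an exercise, and the scatter is random.)

The substrate is the limiting reagent in zeta and theta, against 5.00 equiv of reagent, and one number read from Thursday's run carries the reckoning.

| setting | Thursday's | zeta | theta |
|---|---|---|---|
| substrate | 0.30 M | 0.20 M | 0.20 M |
| reagent | 5 equiv | 5.00 equiv | 5.00 equiv |
| free catalyst | 0.057 mol% | 0.057 mol% | 0.25 mol% |
| remark | run made earlier |  |  |
| time |  | 3.0 d | 3.0 d |

- Thursday's (time / h: target / %): 0.833: 0; 2.00: 3; 4.00: 5; 6.00: 9; 8.00: 12; 12.0: 18; 15.0: 21

(each reading ± 2 percentage points)

- the earlier runs were read with a standard deviation of 2 percentage points
- reactions considered so far: 2 free catalyst <-> resting dimer; catalyst intermediate C -> free catalyst + target; reagent + free catalyst <-> catalyst intermediate A; substrate + catalyst intermediate A <-> catalyst intermediate B; catalyst intermediate B <-> by-product + catalyst intermediate C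
- no earlier run changes the charge of free catalyst; that part of a forecast is a guess

* the flask that ends with the higher amount of target, in percent of the substrate charged, or "neither" when 2 percentage points or less lies between them (zeta / theta / neither)
* final target, as a percentage of the substrate charged, in zeta
* final target, as a percentage of the substrate charged, in theta

1. In the balance of the substrate, target and unreacted substrate make up nearly all of the charge, the catalyst forms holding no more than the 0.25 mol% loading of theta. Each target costs one reagent, so the fraction of reagent left is one minus the target fraction over 5.00, which stays at or above 80.0% in both flasks. With reagent held roughly level, the target fraction is taken as one minus the exponential of minus a constant times time, a pseudo-first-order view of the substrate.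

2. Three inputs feed that constant, tested here on theta. Taking the reading at 12.0 h instead of 15.0 h shifts theta by 1.2 percentage points. Dropping the dependence on reagent shifts it by 7.4 points. A square-root law in catalyst, with the resting dimer as resting state, shifts it by 17 points, more than either other shift.

3. The last reading gives Thursday's constant, 0.0157 /h. As a guess, this reckoning scales it by the ratios of catalyst and reagent concentrations: 0.444 for zeta and 1.95 for theta. This reckoning then gives zeta 39.5% and theta 89.0%.

4. The forecast differs, with 65% for zeta and 94% for theta, and names theta: “Theta should therefore end higher, unless zeta also reaches completion.”

5. The simulation gives 47.2% in zeta and 87.9% in theta, so theta ends higher.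

    2 free catalyst ⇌ resting dimer, settled at all times (K = 2400 /M)
    catalyst intermediate C → free catalyst + target (k = 4.70 /min)
    reagent + free catalyst ⇌ catalyst intermediate A (K = 0.900 /M, k = 11.0 /M/min)
    substrate + catalyst intermediate A ⇌ catalyst intermediate B (K = 10.0 /M, k = 4.10 /M/min)
    catalyst intermediate B ⇌ by-product + catalyst intermediate C (K = 0.150 M, k = 4.10 /min)

6. Against the reckoning, theta stands at 87.9% for 89.0% and zeta at 47.2% for 39.5%. The neighbour is theta with 2.00 equiv of reagent, where the factor falls to 0.780, and 0.0157 /h then reckons 58.6% of target. That neighbour ends with 60.5% target, with 40% of its substrate and 70% of its reagent still unbound.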